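**Plan**
1. Retrosynthesis: the C15 acetate and a C14/C15 acetonide come off first, C6 and C11 are then given back carbonyl groups as helpers, and ring B is opened across C7–C8 and C9–C10 in one [4+2] cut.
2. Enabling feature: ring B is a methylenecyclohexane in which C17=C8–C9 is a latent allene (its C8=C9 π bond is the 2π unit, activated by a C11 ketone), and C7–C6–C5–C10 with the ring A double bond C5=C10 is a latent 2-silyloxy diene.
3. Forward: ring A is bought as β-cyclocitral and turned into diene 4 (3 steps); allenyl ketone 15 carries the whole C11–C16 chain (6 steps); their cycloaddition closes ring B, unites all 20 skeletal carbons and installs the exocyclic methylene.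
4. Stereochemistry: C13/C14 from a reagent-controlled, syn-selective (Z)-crotylboration; C9/C10 from catalyst-controlled face selection and exo geometry in the cycloaddition; C5 from α-face protonation of the C5=C6 enolate (trans-decalin).
5. End game: both helper carbonyls are removed together (reduction, bis-xanthate, radical deoxygenation), then acetonide hydrolysis and selective acetylation of the primary C15 hydroxyl.

Key step: step 10

Remark: labdane numbering is used for the decalin compounds (normal series: 5α-H, 9α-H, 10β-CH3); the carbinol centres formed at C11 (in 13 and 18) are carried as epimer mixtures and left undefined because they are removed later.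

Step 1
Reactants: 1 β-cyclocitral (2,6,6-trimethylcyclohex-1-ene-1-carbaldehyde)
Product: 2 1-(2,6,6-trimethylcyclohex-1-en-1-yl)ethan-1-ol (racemic)
Conditions: MeMgBr, THF, 0 °C; then H2O
Reagents that add atoms: methylmagnesium bromide, C[Mg]Br
Why: Grignard 1,2-addition to the hindered enal, giving a racemic carbinol centre that is destroyed in step 2.

Step 2
Reactants: 2 1-(2,6,6-trimethylcyclohex-1-en-1-yl)ethan-1-ol
Product: 3 1-(2,6,6-trimethylcyclohex-1-en-1-yl)ethan-1-one
Conditions: Pr4N[RuO4] (5 mol %), N-methylmorpholine N-oxide, 4 Å molecular sieves, CH2Cl2, rt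
Reagents that add atoms: none
Why: Ley–Griffith oxidation of the secondary allylic alcohol to the methyl ketone under neutral conditions that leave the tetrasubstituted alkene untouched.

Step 3
Reactants: 3 1-(2,6,6-trimethylcyclohex-1-en-1-yl)ethan-1-one
Product: 4 tert-butyldimethyl{[1-(2,6,6-trimethylcyclohex-1-en-1-yl)ethenyl]oxy}silane (2-silyloxy diene C7=C6(OSi)–C5=C10)
Conditions: TBSOTf, Et3N, CH2Cl2, 0 °C
Reagents that add atoms: tert-butyldimethylsilyl trifluoromethanesulfonate, CC(C)(C)[Si](C)(C)OS(=O)(=O)C(F)(F)F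
Why: soft enolisation and O-silylation (silyl enol ether formation) should take the kinetically favoured proton from the acetyl methyl, the only α-position, to give the cross-conjugated 2-silyloxy diene.

Step 4
Reactants: 5 (tert-butyldimethylsilyloxy)acetaldehyde
Product: 7 (2S,3R)-1-[(tert-butyldimethylsilyl)oxy]-3-methylpent-4-en-2-ol, via O-boryl ether 6 (not isolated)
Conditions: (Z)-crotyl-B(Ipc)2 [(−)-Ipc2BOMe series, freshly prepared], THF/Et2O, −78 °C; then NaOH, H2O2, 0 °C to rt
Reagents that add atoms: (Z)-crotyldiisopinocampheylborane, C/C=C\CB([C@@H]1C[C@@H]2C[C@H]([C@H]1C)C2(C)C)[C@@H]1C[C@@H]2C[C@H]([C@H]1C)C2(C)C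
Why: Brown (Z)-crotylboration through a chair Zimmerman–Traxler transition state should give the syn C13-methyl/C14-hydroxyl pair from the Z geometry, while the isopinocampheyl groups derived from (+)-α-pinene select the aldehyde face that leads to the (2S,3R) isomer.

Step 5
Reactants: 7 (2S,3R)-1-[(tert-butyldimethylsilyl)oxy]-3-methylpent-4-en-2-ol
Product: 9 (4S)-4-[(2R)-but-3-en-2-yl]-2,2-dimethyl-1,3-dioxolane, via diol 8 (not isolated)
Conditions: camphorsulfonic acid (cat.), MeOH, rt; then 2,2-dimethoxypropane, acetone, rt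
Reagents that add atoms: 2,2-dimethoxypropane, COC(C)(C)OC
Why: acid-catalysed methanolysis of the primary silyl ether followed by acetonide formation protects the 1,2-diol as one robust unit without touching either stereocentre.

Step 6
Reactants: 9 (4S)-4-[(2R)-but-3-en-2-yl]-2,2-dimethyl-1,3-dioxolane
Product: 11 (3R)-3-[(4S)-2,2-dimethyl-1,3-dioxolan-4-yl]butan-1-ol, via B-alkyl-9-BBN 10 (not isolated)
Conditions: 9-borabicyclo[3.3.1]nonane (9-BBN), THF, 0 °C to rt; then NaOH, H2O2
Reagents that add atoms: hydrogen peroxide, OO (oxygen of the product); 9-borabicyclo[3.3.1]nonane, B1C2CCCC1CCC2 (boron framework of intermediate 10 only)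
Why: anti-Markovnikov hydroboration–oxidation of the monosubstituted alkene with a bulky borane should give the primary C11 alcohol without affecting the stereocentres.

Step 7
Reactants: 11 (3R)-3-[(4S)-2,2-dimethyl-1,3-dioxolan-4-yl]butan-1-ol
Product: 12 (3R)-3-[(4S)-2,2-dimethyl-1,3-dioxolan-4-yl]butanal
Conditions: Pr4N[RuO4] (5 mol %), N-methylmorpholine N-oxide, 4 Å molecular sieves, CH2Cl2, rt
Reagents that add atoms: none
Why: Ley–Griffith oxidation stops at the aldehyde, and the C13 stereocentre is β to the carbonyl and cannot epimerise.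

Step 8
Reactants: 12 (3R)-3-[(4S)-2,2-dimethyl-1,3-dioxolan-4-yl]butanal
Product: 13 (6R)-6-[(4S)-2,2-dimethyl-1,3-dioxolan-4-yl]hept-1-yn-4-ol (C4 epimers)
Conditions: propargyl bromide, Zn, THF, 0 °C to rt; then H2O
Reagents that add atoms: 3-bromoprop-1-yne (propargyl bromide), C#CCBr
Why: Barbier propargylation through the allenylzinc species (SE2′) should give the homopropargylic alcohol, whose new carbinol centre is oxidised in the next step.

Step 9
Reactants: 13 (6R)-6-[(4S)-2,2-dimethyl-1,3-dioxolan-4-yl]hept-1-yn-4-ol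
Product: 15 (6R)-6-[(4S)-2,2-dimethyl-1,3-dioxolan-4-yl]hepta-1,2-dien-4-one, via propargyl ketone 14 (not isolated)
Conditions: Dess–Martin periodinane (1,1,1-triacetoxy-1,1-dihydro-1,2-benziodoxol-3(1H)-one), CH2Cl2, 0 °C to rt; then Et3N (cat.), 0 °C
Reagents that add atoms: none
Why: Dess–Martin oxidation gives the β,γ-acetylenic ketone, whose acidic methylene allows amine-catalysed propargyl-to-allenyl isomerisation to the conjugated allenyl ketone.

Step 10
Reactants: 4 tert-butyldimethyl{[1-(2,6,6-trimethylcyclohex-1-en-1-yl)ethenyl]oxy}silane; 15 (6R)-6-[(4S)-2,2-dimethyl-1,3-dioxolan-4-yl]hepta-1,2-dien-4-one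
Product: 17 (13R,14S)-14,15-(isopropylidenedioxy)labd-8(17)-ene-6,11-dione (5α-H, 9α-H, 10β-CH3), via silyl enol ether cycloadduct 16 (not isolated)
Conditions: 4 (1.5 equiv), 15, o-tolyl-CBS oxazaborolidine·HNTf2 [N-protonated 3,3-diphenyl-1-(2-methylphenyl)tetrahydropyrrolo[1,2-c][1,3,2]oxazaborole triflimide] (20 mol %; the enantiomer that gives the 9α-H, 10β-CH3 cycloadduct), CH2Cl2, −78 to −20 °C; then Bu4NF, AcOH, THF, 0 °C; crude 17 is used at once
Reagents that add atoms: none
Why: Proposed new method: the N-protonated oxazaborolidine binds the C11 carbonyl of 15 and activates the conjugated C8=C9 bond of the allene, so the nucleophilic C7 terminus of the silyl enol ether in 4 bonds to the central allene carbon C8 and the developing boron dienolate closes through C9 onto the fully substituted, silyloxyallyl-cation-like C10 in a concerted but highly asynchronous [4+2] cycloaddition that leaves C8=C17 as the exocyclic methylene and C5=C6 as the silyl enol ether 16. The closest known reaction types are the oxazaborolidinium-catalysed Diels–Alder reactions of 2-silyloxy dienes with enones and acrylates, the Lewis-acid Diels–Alder reactions of hindered 2-silyloxy dienes that build vicinal quaternary and tertiary centres, and the oxazaborolidine-catalysed [2+2] cycloadditions of allenoates, whereas an allenyl ketone combined with a tetrasubstituted diene terminus under chiral Lewis acid control is without precedent. Ring B closes in the [4+2] mode, which in the stepwise limit is a Mukaiyama–Michael addition followed by a 6-endo-trig (enol-exo) Michael closure of C9 on C10. C9 and C10 are created together, their absolute sense by the catalyst, which has to shield one face of the bound C8=C9 bond and leave the C9 Re face open, and their relative sense by an exo orientation of the acyl group, because the endo quadrant under C5 is blocked by the C4 gem-dimethyl group, which places C11 cis to the C10 methyl as in the target. C5 is created in the desilylation, where the C5=C6 enolate is protonated on the α face, anti to the axial methyl groups on C10 and C4, to give the trans-fused decalone, which is also the thermodynamically preferred ring fusion. The step needs C7-to-C8 regioselectivity (secured by the enol ether polarity of 4 and the large LUMO coefficient at the central allene carbon), reaction at the conjugated instead of the terminal allene π bond and six- instead of four-membered closure (secured by the s-cis diene and the stabilised tertiary C10 terminus), and exo and facial selectivity as described.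

Step 11
Reactants: 17 (13R,14S)-14,15-(isopropylidenedioxy)labd-8(17)-ene-6,11-dione
Product: 18 (13R,14S)-14,15-(isopropylidenedioxy)labd-8(17)-ene-6β,11-diol (C11 epimers)
Conditions: LiAlH4, Et2O, −78 °C to rt
Reagents that add atoms: none
Why: hydride reduction of both ketones is fast and non-equilibrating, so the exocyclic alkene should not move into conjugation, and hydride should enter C6 from the open α face to give the axial 6β-alcohol.

Step 12
Reactants: 18 (13R,14S)-14,15-(isopropylidenedioxy)labd-8(17)-ene-6β,11-diol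
Product: 19 6β,11-bis(S-methyl xanthate) of 18 [O,O′-diester with S-methyl dithiocarbonic acid]
Conditions: NaH, imidazole (cat.), CS2, MeI, THF, 0 °C to reflux
Reagents that add atoms: carbon disulfide, S=C=S; iodomethane, CI
Why: xanthate formation from the alkoxides, the first half of a Barton–McCombie deoxygenation, uses the small electrophile CS2 because the axial C6 alkoxide is hindered.

Step 13
Reactants: 19 6β,11-bis(S-methyl xanthate)
Product: 20 (13R,14S)-14,15-(isopropylidenedioxy)labd-8(17)-ene
Conditions: Bu3SnH (0.3 M, excess), AIBN (cat.), toluene, 90 °C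
Reagents that add atoms: none
Why: Barton–McCombie deoxygenation replaces both C–O bonds by C–H through secondary radicals that should abstract hydrogen from the concentrated stannane faster than they add 3-exo to the C8=C17 bond, which removes both helper oxygens and leaves no stereocentre at C6 or C11.

Step 14
Reactants: 20 (13R,14S)-14,15-(isopropylidenedioxy)labd-8(17)-ene
Product: 21 (13R,14S)-labd-8(17)-ene-14,15-diol
Conditions: AcOH/H2O (4:1), 40 °C
Reagents that add atoms: none
Why: acid-catalysed acetal hydrolysis under conditions too mild to isomerise the exocyclic alkene.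

Step 15
Reactants: 21 (13R,14S)-labd-8(17)-ene-14,15-diol
Product: 22 (13R,14S)-14-hydroxylabd-8(17)-en-15-yl acetate (target; (2S,3R)-2-hydroxy-3-methyl-5-[(1S,4aS,8aS)-5,5,8a-trimethyl-2-methylidenedecahydronaphthalen-1-yl]pentyl acetate)
Conditions: AcCl, 2,4,6-collidine, CH2Cl2, −78 °C
Reagents that add atoms: acetyl chloride, CC(=O)Cl
Why: kinetically selective monoacylation of the primary C15 hydroxyl of the 1,2-diol at low temperature with a hindered base, the secondary C14 hydroxyl next to the C13 branch reacting far more slowly.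

**Compound list**
1 | β-cyclocitral (2,6,6-trimethylcyclohex-1-ene-1-carbaldehyde) | CC1=C(C=O)C(C)(C)CCC1 | starting material
2 | 1-(2,6,6-trimethylcyclohex-1-en-1-yl)ethan-1-ol (racemic) | CC(O)C1=C(C)CCCC1(C)C | intermediate
3 | 1-(2,6,6-trimethylcyclohex-1-en-1-yl)ethan-1-one | CC(=O)C1=C(C)CCCC1(C)C | intermediate
4 | tert-butyldimethyl{[1-(2,6,6-trimethylcyclohex-1-en-1-yl)ethenyl]oxy}silane | C=C(O[Si](C)(C)C(C)(C)C)C1=C(C)CCCC1(C)C | intermediate
5 | (tert-butyldimethylsilyloxy)acetaldehyde | O=CCO[Si](C)(C)C(C)(C)C | starting material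
6 | O-[bis(isopinocampheyl)boryl] ether of 7 | C=C[C@@H](C)[C@H](OB([C@@H]1C[C@@H]2C[C@H]([C@H]1C)C2(C)C)[C@@H]1C[C@@H]2C[C@H]([C@H]1C)C2(C)C)CO[Si](C)(C)C(C)(C)C | intermediate (not isolated)
7 | (2S,3R)-1-[(tert-butyldimethylsilyl)oxy]-3-methylpent-4-en-2-ol | C=C[C@@H](C)[C@H](O)CO[Si](C)(C)C(C)(C)C | intermediate
8 | (2S,3R)-3-methylpent-4-ene-1,2-diol | C=C[C@@H](C)[C@H](O)CO | intermediate (not isolated)
9 | (4S)-4-[(2R)-but-3-en-2-yl]-2,2-dimethyl-1,3-dioxolane | C=C[C@@H](C)[C@H]1COC(C)(C)O1 | intermediate
10 | 9-{(3R)-3-[(4S)-2,2-dimethyl-1,3-dioxolan-4-yl]butyl}-9-borabicyclo[3.3.1]nonane | B1(CC[C@@H](C)[C@H]2COC(C)(C)O2)C2CCCC1CCC2 | intermediate (not isolated)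
11 | (3R)-3-[(4S)-2,2-dimethyl-1,3-dioxolan-4-yl]butan-1-ol | OCC[C@@H](C)[C@H]1COC(C)(C)O1 | intermediate
12 | (3R)-3-[(4S)-2,2-dimethyl-1,3-dioxolan-4-yl]butanal | O=CC[C@@H](C)[C@H]1COC(C)(C)O1 | intermediate
13 | (6R)-6-[(4S)-2,2-dimethyl-1,3-dioxolan-4-yl]hept-1-yn-4-ol (C4 epimers) | C#CCC(O)C[C@@H](C)[C@H]1COC(C)(C)O1 | intermediate
14 | (6R)-6-[(4S)-2,2-dimethyl-1,3-dioxolan-4-yl]hept-1-yn-4-one | C#CCC(=O)C[C@@H](C)[C@H]1COC(C)(C)O1 | intermediate (not isolated)
15 | (6R)-6-[(4S)-2,2-dimethyl-1,3-dioxolan-4-yl]hepta-1,2-dien-4-one | C=C=CC(=O)C[C@@H](C)[C@H]1COC(C)(C)O1 | intermediate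
16 | (13R,14S)-6-[(tert-butyldimethylsilyl)oxy]-14,15-(isopropylidenedioxy)labda-5,8(17)-dien-11-one (9α-H, 10β-CH3) | C=C1CC(O[Si](C)(C)C(C)(C)C)=C2C(C)(C)CCC[C@]2(C)[C@H]1C(=O)C[C@@H](C)[C@H]3COC(C)(C)O3 | intermediate (not isolated)
17 | (13R,14S)-14,15-(isopropylidenedioxy)labd-8(17)-ene-6,11-dione (5α-H, 9α-H, 10β-CH3) | C=C1CC(=O)[C@H]2C(C)(C)CCC[C@]2(C)[C@H]1C(=O)C[C@@H](C)[C@H]3COC(C)(C)O3 | intermediate
18 | (13R,14S)-14,15-(isopropylidenedioxy)labd-8(17)-ene-6β,11-diol (C11 epimers) | C=C1C[C@@H](O)[C@H]2C(C)(C)CCC[C@]2(C)[C@H]1C(O)C[C@@H](C)[C@H]3COC(C)(C)O3 | intermediate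
19 | 6β,11-bis(S-methyl xanthate) of 18 | C=C1C[C@@H](OC(=S)SC)[C@H]2C(C)(C)CCC[C@]2(C)[C@H]1C(OC(=S)SC)C[C@@H](C)[C@H]3COC(C)(C)O3 | intermediate
20 | (13R,14S)-14,15-(isopropylidenedioxy)labd-8(17)-ene | C=C1CC[C@H]2C(C)(C)CCC[C@]2(C)[C@H]1CC[C@@H](C)[C@H]3COC(C)(C)O3 | intermediate
21 | (13R,14S)-labd-8(17)-ene-14,15-diol | C=C1CC[C@H]2C(C)(C)CCC[C@]2(C)[C@H]1CC[C@@H](C)[C@H](O)CO | intermediate
22 | (13R,14S)-14-hydroxylabd-8(17)-en-15-yl acetate, (5S,9S,10S,13R,14S) | C=C1CC[C@H]2C(C)(C)CCC[C@]2(C)[C@H]1CC[C@@H](C)[C@H](O)COC(C)=O | target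

Total step count: 15
Longest linear sequence: 12 steps (5 to 22, steps 4 to 15)

**Steps most likely to fail**

Step 10 (Proposed new method). The catalyst may discriminate the faces poorly at the very hindered diene terminus. The reaction may also stop at the open-chain Michael adduct after silyl transfer, or close to a cyclobutane instead of ring B. The fallback replaces catalyst control by auxiliary control, which is known for chiral 2-amino-1,3-dienes. It sets out from ketone 3, which is condensed with (S)-2-(methoxymethyl)pyrrolidine (TiCl4, Et3N, toluene) to give (S)-2-(methoxymethyl)-1-[1-(2,6,6-trimethylcyclohex-1-en-1-yl)ethenyl]pyrrolidine F1. This aminodiene should add to allenyl ketone 15 without Lewis acid (toluene, −20 °C to rt) to give (13R,14S)-14,15-(isopropylidenedioxy)-6-[(S)-2-(methoxymethyl)pyrrolidin-1-yl]labda-5,8(17)-dien-11-one F2. Buffered hydrolysis (AcOH, NaOAc, H2O, THF) releases the auxiliary and gives diketone 17, where the route is rejoined.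

Step 11. While diketone 17 is handled or exposed to the basic hydride, the exocyclic double bond may migrate into conjugation with either carbonyl, since C7 and C9 are both doubly activated, or C9 may epimerise. The fallback re-orders the unmasking so that the two carbonyls never coexist. It sets out from cycloadduct 16, isolated without fluoride treatment. LiAlH4 (Et2O, −78 °C) should reduce only the C11 ketone to give (13R,14S)-6-[(tert-butyldimethylsilyl)oxy]-14,15-(isopropylidenedioxy)labda-5,8(17)-dien-11-ol F3. Bu4NF/AcOH (THF, 0 °C) then unveils the ring ketone with α-face protonation at C5 to give (13R,14S)-11-hydroxy-14,15-(isopropylidenedioxy)labd-8(17)-en-6-one F4. A second LiAlH4 reduction gives diol 18, where the route is rejoined.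

Step 12. Thioacylation of the axial C6 alkoxide, which is 1,3-diaxial to the methyl groups on C10 and C4, may be incomplete, or the C6 xanthate may undergo thermal syn-elimination. The fallback places the C6 hydroxyl in the less hindered equatorial position by an electron-transfer reduction under thermodynamic control. It sets out from diketone 17, which is reduced with SmI2, H2O and Et3N (THF, rt) to give (13R,14S)-14,15-(isopropylidenedioxy)labd-8(17)-ene-6α,11-diol F5. NaH, CS2 and MeI convert it into the 6α,11-bis(S-methyl xanthate) F6, and Bu3SnH/AIBN (toluene, 90 °C) gives 20, where the route is rejoined.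

**Further compounds**
F1 | step 10 | (S)-2-(methoxymethyl)-1-[1-(2,6,6-trimethylcyclohex-1-en-1-yl)ethenyl]pyrrolidine | C=C(N1CCC[C@H]1COC)C1=C(C)CCCC1(C)C
F2 | step 10 | (13R,14S)-14,15-(isopropylidenedioxy)-6-[(S)-2-(methoxymethyl)pyrrolidin-1-yl]labda-5,8(17)-dien-11-one | C=C1CC(N3CCC[C@H]3COC)=C2C(C)(C)CCC[C@]2(C)[C@H]1C(=O)C[C@@H](C)[C@H]4COC(C)(C)O4
F3 | step 11 | (13R,14S)-6-[(tert-butyldimethylsilyl)oxy]-14,15-(isopropylidenedioxy)labda-5,8(17)-dien-11-ol (C11 epimers) | C=C1CC(O[Si](C)(C)C(C)(C)C)=C2C(C)(C)CCC[C@]2(C)[C@H]1C(O)C[C@@H](C)[C@H]3COC(C)(C)O3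
F4 | step 11 | (13R,14S)-11-hydroxy-14,15-(isopropylidenedioxy)labd-8(17)-en-6-one (C11 epimers) | C=C1CC(=O)[C@H]2C(C)(C)CCC[C@]2(C)[C@H]1C(O)C[C@@H](C)[C@H]3COC(C)(C)O3
F5 | step 12 | (13R,14S)-14,15-(isopropylidenedioxy)labd-8(17)-ene-6α,11-diol (C11 epimers) | C=C1C[C@H](O)[C@H]2C(C)(C)CCC[C@]2(C)[C@H]1C(O)C[C@@H](C)[C@H]3COC(C)(C)O3
F6 | step 12 | 6α,11-bis(S-methyl xanthate) of F5 | C=C1C[C@H](OC(=S)SC)[C@H]2C(C)(C)CCC[C@]2(C)[C@H]1C(OC(=S)SC)C[C@@H](C)[C@H]3COC(C)(C)O3
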